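**Assumption:** the SMILES is read as (2S,6R)-2-(4-hydroxy-3-methoxyphenyl)-6-[(1S)-1-hydroxy-2-(4-hydroxyphenyl)ethyl]oxan-4-one. In diarylheptanoid numbering (C1 carries the guaiacyl ring, C7 the 4-hydroxyphenyl ring) this is a 1,5-epoxy-3-one with a 2,6-cis ring and a 5R,6S (anti) diol pattern. L-Tyrosine and dehydrozingerone are taken as cheap commercial materials.

## Retrosynthetic overview

1. The pyranone is opened at O–C1: it is the 6-endo oxa-Michael adduct of the unprotected linear diarylheptanoid (1E,5R,6S)-5,6-dihydroxy-1-en-3-one, as in the presumed biosynthesis. This is the only ring formed and it is formed last, with C1 set by thermodynamic 2,6-cis control.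
2. The linear enone is cut at C4–C5: Felkin-controlled Mukaiyama aldol of the dienol silyl ether of dehydrozingerone with an (S)-α-silyloxy aldehyde. Aldol, global desilylation and ring closure are run in one flask.
3. The aldehyde (C5–C7 plus the 4-hydroxyphenyl ring, C6 stereocentre) comes from L-tyrosine: diazotisation with retention, esterification, bis-silylation, partial reduction.
4. The dienol silyl ether (C1–C4 plus the guaiacyl ring) comes from dehydrozingerone in one double silylation.

## Route

**Step 1**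
Reactants: 1 L-tyrosine
Product: 2 (S)-2-hydroxy-3-(4-hydroxyphenyl)propanoic acid
Conditions: NaNO2, 1 M aq. H2SO4, 0 °C to rt
Reagents that add atoms: water, O
Why: Diazotisation of the α-amino acid; the carboxylate displaces N2 to give an α-lactone that water reopens, so two inversions give net retention and the S centre (later C6) is kept.

**Step 2**
Reactants: 2 (S)-2-hydroxy-3-(4-hydroxyphenyl)propanoic acid
Product: 3 methyl (S)-2-hydroxy-3-(4-hydroxyphenyl)propanoate
Conditions: MeOH, cat. H2SO4, reflux
Reagents that add atoms: methanol, CO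
Why: Fischer esterification in a large excess of methanol; the stereocentre is not involved and the phenol and secondary alcohol are inert.

**Step 3**
Reactants: 3 methyl (S)-2-hydroxy-3-(4-hydroxyphenyl)propanoate
Product: 4 methyl (S)-2-[(tert-butyldimethylsilyl)oxy]-3-{4-[(tert-butyldimethylsilyl)oxy]phenyl}propanoate
Conditions: TBSCl (2.5 equiv), imidazole (5 equiv), DMF, rt
Reagents that add atoms: tert-butyldimethylsilyl chloride (TBSCl), CC(C)(C)[Si](C)(C)Cl
Why: Corey silylation of both hydroxyls in one operation; the bulky, non-chelating α-OTBS group is what later enforces Felkin selectivity.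

**Step 4**
Reactants: 4 methyl (S)-2-[(tert-butyldimethylsilyl)oxy]-3-{4-[(tert-butyldimethylsilyl)oxy]phenyl}propanoate
Product: 5 (S)-2-[(tert-butyldimethylsilyl)oxy]-3-{4-[(tert-butyldimethylsilyl)oxy]phenyl}propanal
Conditions: i-Bu2AlH (DIBAL-H, 1.1 equiv), CH2Cl2, −78 °C; MeOH, then aq. KNaC4H4O6 (Rochelle salt); used crude at once
Reagents that add atoms: none
Why: Partial ester reduction; the α-silyloxy tetrahedral aluminium hemiacetal is stable at −78 °C and releases the aldehyde only on work-up, and immediate use avoids epimerisation of the α-centre.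

**Step 5**
Reactants: 6 dehydrozingerone, (E)-4-(4-hydroxy-3-methoxyphenyl)but-3-en-2-one
Product: 7 (E)-2-[(tert-butyldimethylsilyl)oxy]-4-{4-[(tert-butyldimethylsilyl)oxy]-3-methoxyphenyl}buta-1,3-diene
Conditions: TBSOTf (2.3 equiv), Et3N (4 equiv), CH2Cl2, 0 °C; pentane/cold aq. NaHCO3 work-up
Reagents that add atoms: tert-butyldimethylsilyl trifluoromethanesulfonate (TBSOTf), CC(C)(C)[Si](C)(C)OS(=O)(=O)C(F)(F)F
Why: Soft enolisation/O-silylation; the methyl group is the only enolisable position, so one dienol ether forms, and the phenol is silylated in the same pot.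

**Step 6**
Reactants: 5 (S)-2-[(tert-butyldimethylsilyl)oxy]-3-{4-[(tert-butyldimethylsilyl)oxy]phenyl}propanal; 7 (E)-2-[(tert-butyldimethylsilyl)oxy]-4-{4-[(tert-butyldimethylsilyl)oxy]-3-methoxyphenyl}buta-1,3-diene
Product: 10 (2S,6R)-2-(4-hydroxy-3-methoxyphenyl)-6-[(1S)-1-hydroxy-2-(4-hydroxyphenyl)ethyl]oxan-4-one, via tris-TBS Felkin aldol adduct 8 (not isolated), via linear tetraol enone 9 (not isolated)
Conditions: BF3·OEt2 (1.5 equiv), 7 (1.5 equiv), CH2Cl2, −78 °C, 2 h; then MeCN, 48% aq. HF (excess), 0 °C to rt, 16 h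
Reagents that add atoms: none
Why: Proposed new method: a one-flask merger of three individually known events. (i) BF3-promoted Mukaiyama aldol of the CH2 terminus of 7 with aldehyde 5 through the open polar Felkin–Anh (Cornforth) transition state, nucleophile anti to the C–OTBS bond, which sets C5 as R (5,6-anti; expected dr about 5–10:1, minor epimer removed by chromatography). (ii) Cleavage of all four Si–O bonds by HF/HBF4, giving the presumed biosynthetic precursor 9. (iii) Acid-catalysed, reversible 6-endo-trig oxa-Michael addition of the 5-OH to the protonated styryl ketone, where the 4-hydroxy-3-methoxyphenyl group stabilises the benzylic cation and the 6-OH stays free because it could only close a seven-membered ring; equilibration gives the diequatorial 2,6-cis pyranone and so sets pyran C2 as S. The closest known reaction type is the stepwise Mukaiyama aldol followed by acid-mediated oxa-conjugate cyclisation of β-hydroxy enones to cis-2,6-disubstituted tetrahydropyran-4-ones (a formal hetero-Diels–Alder reaction of a 2-silyloxydiene with an aldehyde).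

## Compound list

1 | L-tyrosine, (S)-2-amino-3-(4-hydroxyphenyl)propanoic acid | N[C@@H](Cc1ccc(O)cc1)C(=O)O | starting material
2 | (S)-2-hydroxy-3-(4-hydroxyphenyl)propanoic acid | O[C@@H](Cc1ccc(O)cc1)C(=O)O | intermediate
3 | methyl (S)-2-hydroxy-3-(4-hydroxyphenyl)propanoate | COC(=O)[C@@H](O)Cc1ccc(O)cc1 | intermediate
4 | methyl (S)-2-[(tert-butyldimethylsilyl)oxy]-3-{4-[(tert-butyldimethylsilyl)oxy]phenyl}propanoate | COC(=O)[C@@H](O[Si](C)(C)C(C)(C)C)Cc1ccc(O[Si](C)(C)C(C)(C)C)cc1 | intermediate
5 | (S)-2-[(tert-butyldimethylsilyl)oxy]-3-{4-[(tert-butyldimethylsilyl)oxy]phenyl}propanal | O=C[C@@H](O[Si](C)(C)C(C)(C)C)Cc1ccc(O[Si](C)(C)C(C)(C)C)cc1 | intermediate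
6 | dehydrozingerone, (E)-4-(4-hydroxy-3-methoxyphenyl)but-3-en-2-one | COc1cc(/C=C/C(C)=O)ccc1O | starting material
7 | (E)-2-[(tert-butyldimethylsilyl)oxy]-4-{4-[(tert-butyldimethylsilyl)oxy]-3-methoxyphenyl}buta-1,3-diene | COc1cc(/C=C/C(=C)O[Si](C)(C)C(C)(C)C)ccc1O[Si](C)(C)C(C)(C)C | intermediate
8 | (1E,5R,6S)-6-[(tert-butyldimethylsilyl)oxy]-1-{4-[(tert-butyldimethylsilyl)oxy]-3-methoxyphenyl}-7-{4-[(tert-butyldimethylsilyl)oxy]phenyl}-5-hydroxyhept-1-en-3-one (5,6-anti) | COc1cc(/C=C/C(=O)C[C@@H](O)[C@@H](O[Si](C)(C)C(C)(C)C)Cc2ccc(O[Si](C)(C)C(C)(C)C)cc2)ccc1O[Si](C)(C)C(C)(C)C | intermediate (not isolated)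
9 | (1E,5R,6S)-5,6-dihydroxy-1-(4-hydroxy-3-methoxyphenyl)-7-(4-hydroxyphenyl)hept-1-en-3-one (5,6-anti diol) | COc1cc(/C=C/C(=O)C[C@@H](O)[C@@H](O)Cc2ccc(O)cc2)ccc1O | intermediate (not isolated)
10 | (2S,6R)-2-(4-hydroxy-3-methoxyphenyl)-6-[(1S)-1-hydroxy-2-(4-hydroxyphenyl)ethyl]oxan-4-one (2,6-cis) | COc1cc([C@@H]2CC(=O)C[C@H]([C@@H](O)Cc3ccc(O)cc3)O2)ccc1O | target

## Step count

- Total steps: 6.
- Longest linear sequence: 5 steps (1 → 2 → 3 → 4 → 5 → 10); the branch 6 → 7 is one step.

## Three steps most likely to fail, with fallbacks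

**Step 6 (one-flask aldol/desilylation/oxa-Michael).** The risks are modest Felkin selectivity, acid dehydration of the β-hydroxy ketone to the cross-conjugated dienone, and incomplete cyclisation. The fallback sets out from 5 and comes back at 10. Aldehyde 5 is treated with acetone and L-proline (30 mol%, DMSO, rt). The proline enamine attacks the Re face of the aldehyde, which is also the Felkin face, so catalyst and substrate control reinforce each other and give (4R,5S)-5-[(tert-butyldimethylsilyl)oxy]-6-{4-[(tert-butyldimethylsilyl)oxy]phenyl}-4-hydroxyhexan-2-one F1. F1 is condensed with commercial vanillin under pyrrolidine/AcOH in toluene at 40 °C. Enamine aldol condensation at the methyl group builds the C1=C2 styryl ketone, which closes in the same flask by oxa-Michael addition (Kabbe-type logic) under thermodynamic control to (2S,6R)-6-[(1S)-1-[(tert-butyldimethylsilyl)oxy]-2-{4-[(tert-butyldimethylsilyl)oxy]phenyl}ethyl]-2-(4-hydroxy-3-methoxyphenyl)oxan-4-one F2. 48% aq. HF in MeCN then removes the two silyl groups and gives 10. This fallback makes step 5 unnecessary.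

**Step 4 (partial reduction to a configurationally labile α-silyloxy aldehyde).** The risks are over-reduction and epimerisation. The fallback sets out from 4 and comes back at 5. Ester 4 is reduced fully with LiBH4 (THF/MeOH, 0 °C) to (S)-2-[(tert-butyldimethylsilyl)oxy]-3-{4-[(tert-butyldimethylsilyl)oxy]phenyl}propan-1-ol F3, a stable compound that can be purified and stored. F3 is oxidised with Dess–Martin periodinane (NaHCO3, CH2Cl2, 0 °C) to 5 immediately before use.

**Step 1 (diazotisation of unprotected tyrosine).** The risks are ring nitrosation of the free phenol and loss of the water-soluble product on extraction. The fallback sets out from 1 and comes back at 3. L-Tyrosine is O-benzylated through its divalent copper chelate (CuSO4, NaOH, then BnBr, aq. MeOH) to O-benzyl-L-tyrosine F4, which can also be bought. Diazotisation (NaNO2, H2SO4, aq. dioxane, 0 °C) then proceeds with the same retention on a substrate without a free phenol and gives the readily extracted (S)-3-[4-(benzyloxy)phenyl]-2-hydroxypropanoic acid F5. Fischer esterification (MeOH, cat. H2SO4) gives methyl (S)-3-[4-(benzyloxy)phenyl]-2-hydroxypropanoate F6, and hydrogenolysis (H2, 10% Pd/C, EtOAc) gives 3.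

## Further compounds

F1 | step 6 | (4R,5S)-5-[(tert-butyldimethylsilyl)oxy]-6-{4-[(tert-butyldimethylsilyl)oxy]phenyl}-4-hydroxyhexan-2-one | CC(=O)C[C@@H](O)[C@@H](O[Si](C)(C)C(C)(C)C)Cc1ccc(O[Si](C)(C)C(C)(C)C)cc1
F2 | step 6 | (2S,6R)-6-[(1S)-1-[(tert-butyldimethylsilyl)oxy]-2-{4-[(tert-butyldimethylsilyl)oxy]phenyl}ethyl]-2-(4-hydroxy-3-methoxyphenyl)oxan-4-one | COc1cc([C@@H]2CC(=O)C[C@H]([C@@H](O[Si](C)(C)C(C)(C)C)Cc3ccc(O[Si](C)(C)C(C)(C)C)cc3)O2)ccc1O
F3 | step 4 | (S)-2-[(tert-butyldimethylsilyl)oxy]-3-{4-[(tert-butyldimethylsilyl)oxy]phenyl}propan-1-ol | OC[C@@H](O[Si](C)(C)C(C)(C)C)Cc1ccc(O[Si](C)(C)C(C)(C)C)cc1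
F4 | step 1 | O-benzyl-L-tyrosine, (S)-2-amino-3-[4-(benzyloxy)phenyl]propanoic acid | N[C@@H](Cc1ccc(OCc2ccccc2)cc1)C(=O)O
F5 | step 1 | (S)-3-[4-(benzyloxy)phenyl]-2-hydroxypropanoic acid | O[C@@H](Cc1ccc(OCc2ccccc2)cc1)C(=O)O
F6 | step 1 | methyl (S)-3-[4-(benzyloxy)phenyl]-2-hydroxypropanoate | COC(=O)[C@@H](O)Cc1ccc(OCc2ccccc2)cc1
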